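**Strategy.** Prinsepiol is a C2-symmetric 3,7-dioxabicyclo[3.3.0]octane in which the methylenes C4 and C8 sit on the carbinol carbons C5 and C1 and are each bonded to the benzylic oxygen (O3, O7) of the other half. They are therefore introduced as the CH2 groups of two terminal oxiranes, made in one operation by twofold, Felkin–Anh-controlled methylene transfer from iodomethyllithium to a C2-symmetric 1,4-diaryl-1,4-bis(silyloxy)butane-2,3-dione. This forms C1–C8 and C5–C4 and sets C1 and C5 from the C2/C6 silyloxy stereocentres. The dione comes from two catalytic asymmetric alkynylations of O-benzylvanillin and oxidation of the alkyne; fluoride-triggered double epoxide opening then closes rings A and B, and hydrogenolysis frees the phenols.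

Key step: step 6

Locants: C1/C5 are the ring-fusion carbinol carbons, C2/C6 the aryl-bearing carbons, C4/C8 the methylenes; ring A is C1–C2–O3–C4–C5, ring B is C5–C6–O7–C8–C1; Ar = 4-(benzyloxy)-3-methoxyphenyl.

Assumption: (S)-BINOL is taken to direct alkynylzinc reagents to the Si face of aromatic aldehydes, as it does alkylzinc reagents; should the opposite sense be found, (R)-BINOL would be used in steps 1 and 3.

**Step 1**
Reactants: 1 4-(benzyloxy)-3-methoxybenzaldehyde; 2 ethynyltrimethylsilane
Product: 3 (R)-1-[4-(benzyloxy)-3-methoxyphenyl]-3-(trimethylsilyl)prop-2-yn-1-ol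
Conditions: 2 (2 equiv), Et2Zn (2 equiv), Cy2NH (5 mol %), Et2O, rt; (S)-BINOL (40 mol %), Ti(OiPr)4 (1 equiv); 1, rt
Reagents that add atoms: none
Why: Catalytic enantioselective alkynylzinc addition to an aromatic aldehyde under BINOL–Ti(OiPr)4 control, in which the (S)-BINOL titanate should direct the alkynyl group to the Si face and so set the (R) carbinol that becomes C2.

**Step 2**
Reactants: 3 (R)-1-Ar-3-(trimethylsilyl)prop-2-yn-1-ol
Product: 5 {[(1S)-1-[4-(benzyloxy)-3-methoxyphenyl]prop-2-yn-1-yl]oxy}tri(propan-2-yl)silane, via C-trimethylsilyl propargylic silyl ether 4 (not isolated)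
Conditions: TIPSOTf, 2,6-lutidine, CH2Cl2, 0 °C; then MeOH, K2CO3, rt
Reagents that add atoms: triisopropylsilyl trifluoromethanesulfonate, CC(C)[Si](C(C)C)(C(C)C)OS(=O)(=O)C(F)(F)F
Why: Silyl triflate O-silylation of the secondary alcohol followed in the same flask by carbonate-mediated methanolysis of the alkynyl C–SiMe3 bond (protodesilylation), neither of which touches the stereocentre, whose descriptor becomes (S) only because ethynyl ranks below aryl.

**Step 3**
Reactants: 5 (S)-1-Ar-prop-2-yn-1-yl triisopropylsilyl ether; 1 4-(benzyloxy)-3-methoxybenzaldehyde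
Product: 6 (1R,4R)-1,4-bis[4-(benzyloxy)-3-methoxyphenyl]-4-[(triisopropylsilyl)oxy]but-2-yn-1-ol
Conditions: 5 (1 equiv), Et2Zn (1.2 equiv), Cy2NH (5 mol %), Et2O, rt; (S)-BINOL (40 mol %), Ti(OiPr)4 (1 equiv); 1 (1.5 equiv), rt
Reagents that add atoms: none
Why: The same reagent-controlled alkynylzinc addition, now with the zinc acetylide of 5, should again attack the Si face of 1 and set the second (R) carbinol (C6), the remote silyloxy centre having little influence and the minor unsymmetrical diastereomer being removed by chromatography, which raises the enantiomeric purity of the C2-symmetric series by statistical amplification.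

**Step 4**
Reactants: 6 (1R,4R)-1,4-diaryl-4-(triisopropylsilyloxy)but-2-yn-1-ol
Product: 7 (1R,4R)-1,4-bis[4-(benzyloxy)-3-methoxyphenyl]-1,4-bis[(triisopropylsilyl)oxy]but-2-yne
Conditions: TIPSOTf, 2,6-lutidine, CH2Cl2, 0 °C to rt
Reagents that add atoms: triisopropylsilyl trifluoromethanesulfonate, CC(C)[Si](C(C)C)(C(C)C)OS(=O)(=O)C(F)(F)F
Why: Silyl triflate silylation of the remaining secondary benzylic alcohol with a hindered pyridine base, which affects no stereocentre and installs the second bulky, non-chelating ether needed for the key step.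

**Step 5**
Reactants: 7 (1R,4R)-1,4-diaryl-1,4-bis(triisopropylsilyloxy)but-2-yne
Product: 8 (1R,4R)-1,4-bis[4-(benzyloxy)-3-methoxyphenyl]-1,4-bis[(triisopropylsilyl)oxy]butane-2,3-dione
Conditions: KMnO4, NaHCO3, MgSO4, acetone/H2O, 0 °C to rt
Reagents that add atoms: potassium permanganate, [K+].[O-][Mn](=O)(=O)=O
Why: Buffered permanganate oxidation of an internal alkyne to the 1,2-dione through the cyclic manganate ester, chosen because the near-neutral medium should spare the electron-rich arenes, the benzyl and silyl ethers and the enolisable C2–H and C6–H centres, the dione being used at once without chromatography on silica.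

**Step 6**
Reactants: 8 (1R,4R)-1,4-diaryl-1,4-bis(triisopropylsilyloxy)butane-2,3-dione; 9 diiodomethane (one equivalent is consumed at each carbonyl carbon)
Product: 13 (2S,2'S)-2,2'-bis{(R)-[4-(benzyloxy)-3-methoxyphenyl][(triisopropylsilyl)oxy]methyl}-2,2'-bioxirane, via iodohydrin lithium alkoxide 10 (not isolated), via epoxy ketone 11 (not isolated), via epoxy iodohydrin lithium alkoxide 12 (not isolated)
Conditions: CH2I2 (5 equiv), THF, −78 °C; MeLi (1.2 equiv), −78 °C to rt; recool to −78 °C; MeLi (1.5 equiv), −78 °C to rt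
Reagents that add atoms: diiodomethane (second equivalent), ICI
Why: Iodine–lithium exchange between MeLi and CH2I2 in the presence of the dione gives iodomethyllithium, which adds to a carbonyl faster than it deprotonates C2–H or C6–H, and each iodohydrin lithium alkoxide then closes to its oxirane by 3-exo-tet displacement of iodide, so that two equivalents of diiodomethane deliver C8 and C4 and no ring of the target is formed; the closest known reaction type is the halomethyllithium epoxidation of ketones that carry an α-heteroatom stereocentre. C1 is set by polar Felkin–Anh addition: the C2–O bond of the bulky, non-chelating silyl ether lies anti to the incoming carbenoid, which passes the C2 hydrogen, and this gives the Felkin relationship of the two oxygens (anti when the chain is drawn Ar–C2–C1–C8) that later places aryl cis to the tertiary hydroxyl on ring A. The reagent is dosed in two portions with warming in between so that the first alkoxide has become an oxirane before the second carbonyl reacts, since a lithium alkoxide at C1 could chelate the C5 carbonyl and steer the carbenoid to the wrong face; the first portion should stop at mono-addition because the α-alkoxy ketone left behind is much less electrophilic than the 1,2-dione. In epoxy ketone 11 the oxirane C1–O bond and the C6–O bond of the silyl ether can each lie anti to the nucleophile, and both arrangements expose the same face of the C5 carbonyl, so C5 should form with the same sense and give the C2-symmetric product. The step needs 1,2-addition to win over enolisation and over direct attack of MeLi (secured by generating the carbenoid in the presence of the very electrophilic dione at −78 °C) and needs facial selectivity at both carbonyls (secured by the triisopropylsilyl ethers in THF).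

**Step 7**
Reactants: 13 (2S,2'S)-2,2'-bis[(R)-aryl(triisopropylsilyloxy)methyl]-2,2'-bioxirane
Product: 16 (1S,2R,5S,6R)-2,6-bis[4-(benzyloxy)-3-methoxyphenyl]-3,7-dioxabicyclo[3.3.0]octane-1,5-diol, via bis(epoxy) diol 14 (not isolated), via spiro-epoxy tetrahydrofuranol 15 (not isolated)
Conditions: TBAF (4 equiv), THF, 0 °C to 45 °C
Reagents that add atoms: none
Why: Fluoride desilylation frees the C2 and C6 alkoxides, each of which should open the oxirane of the other half at its unhindered CH2 terminus (O3–C4, then O7–C8; intramolecular 5-endo epoxide opening, as in the base-induced formation of 3,6-anhydro sugars from 5,6-epoxides), the fully substituted C1 and C5 disfavouring the oxetane and Payne alternatives, and no stereocentre is touched because only methylene carbons are attacked.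

**Step 8**
Reactants: 16 O,O'-dibenzylprinsepiol
Product: 17 prinsepiol, (1S,2R,5S,6R)-2,6-bis(4-hydroxy-3-methoxyphenyl)-3,7-dioxabicyclo[3.3.0]octane-1,5-diol
Conditions: H2 (1 atm), 10% Pd/C, EtOAc, rt
Reagents that add atoms: none
Why: Catalytic hydrogenolysis of the two aryl benzyl ethers, which should be much faster than cleavage of the hindered dialkyl-type benzylic C2–O3 and C6–O7 bonds when the reaction is run in EtOAc at atmospheric pressure and stopped at full conversion, leaving all four stereocentres untouched.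

**Compound list**

1 | 4-(benzyloxy)-3-methoxybenzaldehyde (O-benzylvanillin) | COc1cc(C=O)ccc1OCc1ccccc1 | starting material
2 | ethynyltrimethylsilane | C#C[Si](C)(C)C | starting material
3 | (R)-1-[4-(benzyloxy)-3-methoxyphenyl]-3-(trimethylsilyl)prop-2-yn-1-ol | COc1cc([C@@H](O)C#C[Si](C)(C)C)ccc1OCc1ccccc1 | intermediate
4 | {[(1R)-1-[4-(benzyloxy)-3-methoxyphenyl]-3-(trimethylsilyl)prop-2-yn-1-yl]oxy}tri(propan-2-yl)silane (not isolated) | COc1cc([C@@H](O[Si](C(C)C)(C(C)C)C(C)C)C#C[Si](C)(C)C)ccc1OCc1ccccc1 | intermediate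
5 | {[(1S)-1-[4-(benzyloxy)-3-methoxyphenyl]prop-2-yn-1-yl]oxy}tri(propan-2-yl)silane (same spatial arrangement as 3) | COc1cc([C@@H](O[Si](C(C)C)(C(C)C)C(C)C)C#C)ccc1OCc1ccccc1 | intermediate
6 | (1R,4R)-1,4-bis[4-(benzyloxy)-3-methoxyphenyl]-4-[(triisopropylsilyl)oxy]but-2-yn-1-ol | COc1cc([C@@H](O[Si](C(C)C)(C(C)C)C(C)C)C#C[C@H](O)c2ccc(OCc3ccccc3)c(OC)c2)ccc1OCc1ccccc1 | intermediate
7 | (1R,4R)-1,4-bis[4-(benzyloxy)-3-methoxyphenyl]-1,4-bis[(triisopropylsilyl)oxy]but-2-yne | COc1cc([C@@H](O[Si](C(C)C)(C(C)C)C(C)C)C#C[C@H](O[Si](C(C)C)(C(C)C)C(C)C)c2ccc(OCc3ccccc3)c(OC)c2)ccc1OCc1ccccc1 | intermediate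
8 | (1R,4R)-1,4-bis[4-(benzyloxy)-3-methoxyphenyl]-1,4-bis[(triisopropylsilyl)oxy]butane-2,3-dione | COc1cc([C@@H](O[Si](C(C)C)(C(C)C)C(C)C)C(=O)C(=O)[C@H](O[Si](C(C)C)(C(C)C)C(C)C)c2ccc(OCc3ccccc3)c(OC)c2)ccc1OCc1ccccc1 | intermediate
9 | diiodomethane | ICI | starting material
10 | lithium (1R,2S,4R)-1,4-bis[4-(benzyloxy)-3-methoxyphenyl]-2-(iodomethyl)-3-oxo-1,4-bis[(triisopropylsilyl)oxy]butan-2-olate (not isolated) | COc1cc([C@@H](O[Si](C(C)C)(C(C)C)C(C)C)[C@@](O[Li])(CI)C(=O)[C@H](O[Si](C(C)C)(C(C)C)C(C)C)c2ccc(OCc3ccccc3)c(OC)c2)ccc1OCc1ccccc1 | intermediate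
11 | (2R)-2-[4-(benzyloxy)-3-methoxyphenyl]-1-{(2S)-2-[(R)-[4-(benzyloxy)-3-methoxyphenyl][(triisopropylsilyl)oxy]methyl]oxiran-2-yl}-2-[(triisopropylsilyl)oxy]ethan-1-one (not isolated) | COc1cc([C@@H](O[Si](C(C)C)(C(C)C)C(C)C)[C@@]2(CO2)C(=O)[C@H](O[Si](C(C)C)(C(C)C)C(C)C)c3ccc(OCc4ccccc4)c(OC)c3)ccc1OCc1ccccc1 | intermediate
12 | lithium (1R,2S)-1-[4-(benzyloxy)-3-methoxyphenyl]-2-{(2S)-2-[(R)-[4-(benzyloxy)-3-methoxyphenyl][(triisopropylsilyl)oxy]methyl]oxiran-2-yl}-3-iodo-1-[(triisopropylsilyl)oxy]propan-2-olate (not isolated) | COc1cc([C@@H](O[Si](C(C)C)(C(C)C)C(C)C)[C@@]2(CO2)[C@](O[Li])(CI)[C@H](O[Si](C(C)C)(C(C)C)C(C)C)c3ccc(OCc4ccccc4)c(OC)c3)ccc1OCc1ccccc1 | intermediate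
13 | (2S,2'S)-2,2'-bis{(R)-[4-(benzyloxy)-3-methoxyphenyl][(triisopropylsilyl)oxy]methyl}-2,2'-bioxirane | COc1cc([C@@H](O[Si](C(C)C)(C(C)C)C(C)C)[C@@]2(CO2)[C@]3(CO3)[C@H](O[Si](C(C)C)(C(C)C)C(C)C)c4ccc(OCc5ccccc5)c(OC)c4)ccc1OCc1ccccc1 | intermediate
14 | (2S,2'S)-2,2'-bis{(R)-[4-(benzyloxy)-3-methoxyphenyl](hydroxy)methyl}-2,2'-bioxirane (not isolated) | COc1cc([C@@H](O)[C@@]2(CO2)[C@]3(CO3)[C@H](O)c4ccc(OCc5ccccc5)c(OC)c4)ccc1OCc1ccccc1 | intermediate
15 | (3S,4R,7S)-4-[4-(benzyloxy)-3-methoxyphenyl]-7-{(R)-[4-(benzyloxy)-3-methoxyphenyl](hydroxy)methyl}-1,5-dioxaspiro[2.4]heptan-7-ol, ring A closed and the C1 oxirane still in place (not isolated) | COc1cc([C@H]2OC[C@](O)([C@H](O)c3ccc(OCc4ccccc4)c(OC)c3)[C@]25CO5)ccc1OCc1ccccc1 | intermediate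
16 | (1S,2R,5S,6R)-2,6-bis[4-(benzyloxy)-3-methoxyphenyl]-3,7-dioxabicyclo[3.3.0]octane-1,5-diol (O,O'-dibenzylprinsepiol) | COc1cc([C@H]2OC[C@]3(O)[C@@H](c4ccc(OCc5ccccc5)c(OC)c4)OC[C@]23O)ccc1OCc1ccccc1 | intermediate
17 | prinsepiol, (1S,2R,5S,6R)-2,6-bis(4-hydroxy-3-methoxyphenyl)-3,7-dioxabicyclo[3.3.0]octane-1,5-diol | COc1cc([C@H]2OC[C@]3(O)[C@@H](c4ccc(O)c(OC)c4)OC[C@]23O)ccc1O | target

**Step count and risk**

Total step count: 8. Longest linear sequence: 8 steps (1 to 17; aldehyde 1 enters twice).

Steps most likely to fail: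

Step 6. The dione may be enolised at C2–H or C6–H by the carbenoid or by MeLi, with loss of configuration. Facial selectivity at the second carbonyl may also be poor if lithium chelation by the oxirane, or by an alkoxide that has not yet closed, overrides the Felkin–Anh preference. The fallback sets out from dione 8. Both carbonyls are methylenated with the non-basic Tebbe reagent Cp2Ti(μ-Cl)(μ-CH2)AlMe2 (THF/pyridine, −40 °C to rt) to give the 2,3-dimethylidene bis(silyl ether) F1. TBAF in THF removes the silyl groups to give the dienediol F2. Hydroxyl-directed epoxidation with VO(acac)2 and t-BuOOH (CH2Cl2, 0 °C) should then place each oxirane oxygen erythro to its neighbouring carbinol, because allylic 1,2-strain with the substituent geminal on the alkene holds the carbinol hydrogen in the alkene plane. This delivers bis(epoxy) diol 14, where the fallback rejoins the route; 14 is cyclised to 16 with TBAF or catalytic t-BuOK as in step 7.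

Step 7. The alkoxides may fail to reach the oxirane CH2 termini in the 5-endo mode at a useful rate, or epoxide migration of the Payne type may scramble the array before the rings close. The fallback sets out from 13. Desilylation with TBAF buffered with AcOH (THF, rt) gives the neutral bis(epoxy) diol 14, which is isolated and treated with MgI2 (toluene/Et2O, rt to 60 °C). Iodide opens each oxirane at CH2 to give the bis(iodohydrin) F3, and the C2 and C6 oxygens, as magnesium alkoxides, then displace iodide in a 5-exo-tet Williamson closure. The double inversion occurs at methylene carbons and has no stereochemical consequence. The sequence rejoins the route at 16.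

Step 5. Over-oxidation may cleave the C1–C5 bond, the hindered alkyne may react slowly, or the product may enolise during work-up. The fallback sets out from alkyne 7. Semihydrogenation over Lindlar catalyst (Pd/CaCO3 poisoned with Pb(OAc)2, quinoline, H2, EtOAc) gives the (Z)-alkene F4. Dihydroxylation with catalytic OsO4 and NMO (acetone/H2O) gives a single erythro diol F5, the two alkene faces being equivalent by symmetry. Double Swern oxidation ((COCl)2, DMSO, Et3N, CH2Cl2, −78 °C) returns to dione 8.

**Further compounds**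

F1 | step 6 | (1R,4R)-1,4-bis[4-(benzyloxy)-3-methoxyphenyl]-2,3-dimethylidene-1,4-bis[(triisopropylsilyl)oxy]butane | COc1cc([C@@H](O[Si](C(C)C)(C(C)C)C(C)C)C(=C)C(=C)[C@H](O[Si](C(C)C)(C(C)C)C(C)C)c2ccc(OCc3ccccc3)c(OC)c2)ccc1OCc1ccccc1
F2 | step 6 | (1R,4R)-1,4-bis[4-(benzyloxy)-3-methoxyphenyl]-2,3-dimethylidenebutane-1,4-diol | COc1cc([C@@H](O)C(=C)C(=C)[C@H](O)c2ccc(OCc3ccccc3)c(OC)c2)ccc1OCc1ccccc1
F3 | step 7 | (1R,2S,3S,4R)-1,4-bis[4-(benzyloxy)-3-methoxyphenyl]-2,3-bis(iodomethyl)butane-1,2,3,4-tetraol | COc1cc([C@@H](O)[C@@](O)(CI)[C@](O)(CI)[C@H](O)c2ccc(OCc3ccccc3)c(OC)c2)ccc1OCc1ccccc1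
F4 | step 5 | (1S,4S,2Z)-1,4-bis[4-(benzyloxy)-3-methoxyphenyl]-1,4-bis[(triisopropylsilyl)oxy]but-2-ene (same spatial arrangement as 7; aryl now outranks the alkenyl carbon) | COc1cc([C@@H](O[Si](C(C)C)(C(C)C)C(C)C)/C=C\[C@H](O[Si](C(C)C)(C(C)C)C(C)C)c2ccc(OCc3ccccc3)c(OC)c2)ccc1OCc1ccccc1
F5 | step 5 | (1R,2R,3S,4R)-1,4-bis[4-(benzyloxy)-3-methoxyphenyl]-1,4-bis[(triisopropylsilyl)oxy]butane-2,3-diol | COc1cc([C@@H](O[Si](C(C)C)(C(C)C)C(C)C)[C@H](O)[C@H](O)[C@H](O[Si](C(C)C)(C(C)C)C(C)C)c2ccc(OCc3ccccc3)c(OC)c2)ccc1OCc1ccccc1
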